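**Retrosynthetic overview**
1. Target ⇐ all-cis oxolane-3-carboxylic acid (CO2H → CH2OH, last step).
2. That acid ⇐ bicyclic enol-ether γ-lactone (dihydrofuro[3,4-c]furanone): one hydrogenation saturates the C=C (sets C2 and C3) and cleaves the benzylic lactone C–O, which turns the lactone carbinol carbon into the benzyl CH2.
3. Bicyclic lactone ⇐ allyl-type α-diazo-β-keto ester: carbenoid cyclopropanation closes γ-lactone and cyclopropane together, then an iodide-triggered Cloke–Wilson expansion in the same pot converts the cyclopropane into the dihydrofuran.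
4. Diazo ester ⇐ (S)-1-arylallyl alcohol + ethyl 3,4,5-trimethoxybenzoylacetate; the alcohol ⇐ 2,4,5-trimethoxybenzaldehyde + vinyl nucleophile (asymmetric addition).
5. Ring order: γ-lactone + cyclopropane (one operation) → dihydrofuran (future oxolane) → lactone opened, oxolane kept.

Assumption: the SMILES is read literally, i.e. (2R,3R,4R) with aryl, CH2OH and benzyl all cis on the oxolane ring.

**Step 1**
Reactants: 1 2,4,5-trimethoxybenzaldehyde; 2 vinylmagnesium bromide
Product: 3 (1S)-1-(2,4,5-trimethoxyphenyl)prop-2-en-1-ol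
Conditions: 2 (2.4 equiv), ZnCl2 (1.2 equiv), THF/toluene, 0 °C (gives divinylzinc); (−)-MIB (10 mol%), 1, toluene, −30 → 0 °C; pH 7 buffer quench
Reagents that add atoms: none
Why: Amino-alcohol-catalysed enantioselective alkenylzinc addition to an aldehyde (Noyori/Oppolzer type), in which the (−)-MIB–zinc chelate delivers the vinyl group to the Si face and so sets the (S)-carbinol.

**Step 2**
Reactants: 3 (1S)-1-(2,4,5-trimethoxyphenyl)prop-2-en-1-ol; 4 ethyl 3-oxo-3-(3,4,5-trimethoxyphenyl)propanoate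
Product: 5 (1S)-1-(2,4,5-trimethoxyphenyl)prop-2-en-1-yl 3-oxo-3-(3,4,5-trimethoxyphenyl)propanoate
Conditions: 4 (1.2 equiv), DMAP (20 mol%), 4 Å MS, toluene, 95 °C
Reagents that add atoms: none
Why: DMAP-catalysed transesterification of a β-keto ester is neutral and exchanges only the acyl–O bond, so the carbinol C–O bond and its (S) configuration are untouched.

**Step 3**
Reactants: 5 (1S)-1-(2,4,5-trimethoxyphenyl)prop-2-en-1-yl 3-oxo-3-(3,4,5-trimethoxyphenyl)propanoate
Product: 6 (1S)-1-(2,4,5-trimethoxyphenyl)prop-2-en-1-yl 2-diazo-3-oxo-3-(3,4,5-trimethoxyphenyl)propanoate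
Conditions: p-ABSA (1.1 equiv), Et3N, MeCN, 0 °C → rt
Reagents that add atoms: 4-acetamidobenzenesulfonyl azide (p-ABSA), CC(=O)Nc1ccc(cc1)S(=O)(=O)N=[N+]=[N-]
Why: Regitz diazo transfer to the doubly activated methylene of a β-keto ester under mild base, with no bond to the stereocentre involved.

**Step 4**
Reactants: 6 (1S)-1-(2,4,5-trimethoxyphenyl)prop-2-en-1-yl 2-diazo-3-oxo-3-(3,4,5-trimethoxyphenyl)propanoate
Product: 8 (3S,3aR)-6-(3,4,5-trimethoxyphenyl)-3-(2,4,5-trimethoxyphenyl)-3a,4-dihydro-1H,3H-furo[3,4-c]furan-1-one, via cyclopropane-fused lactone 7 (not isolated)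
Conditions: Rh2(esp)2 (1 mol%), CH2Cl2, rt, slow addition of 6; then solvent swap, LiI (30 mol%), MeCN, 60 °C; chromatography on Et3N-washed SiO2 to remove the minor 3,3a-cis diastereomer (it would otherwise lower the ee after step 5)
Reagents that add atoms: none
Why: Proposed new method: the Rh carbenoid of 6 cyclopropanates the tethered vinyl group (intramolecular cyclopropanation of an allyl α-diazo-β-keto ester, a known reaction type) through the A(1,3)-minimised conformer with the carbinol H eclipsing the alkene, so the aryl group ends anti to the cyclopropane CH2 and the (S)-carbinol fixes the ring-fusion centre (future C4); iodide then opens the doubly activated cyclopropane of 7 at its unhindered CH2 by homoconjugate SN2 attack and the keto-enolate oxygen displaces iodide 5-exo-tet (nucleophile-catalysed Cloke–Wilson rearrangement, closest precedents being iodide- and DABCO-promoted ring expansions of acyl cyclopropanes), leaving the ring-fusion stereocentre untouched.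

**Step 5**
Reactants: 8 (3S,3aR)-6-(3,4,5-trimethoxyphenyl)-3-(2,4,5-trimethoxyphenyl)-3a,4-dihydro-1H,3H-furo[3,4-c]furan-1-one
Product: 10 (2R,3S,4R)-2-(3,4,5-trimethoxyphenyl)-4-[(2,4,5-trimethoxyphenyl)methyl]oxolane-3-carboxylic acid, via dihydrofuran acid 9 (not isolated)
Conditions: H2 (4 bar), 10% Pd/C, EtOAc (1% AcOH), rt, monitored to stop at uptake of 2 equiv
Reagents that add atoms: none
Why: Benzylic ester hydrogenolysis plus heterogeneous syn-hydrogenation, in which Pd cleaves the electron-rich benzylic lactone C–O bond (giving CH2Ar and CO2H, 9) and adds H2 to the tetrasubstituted enol-ether C=C from the face opposite the C4 benzyl group, so C2–H and C3–H arrive cis to C4–H and the aryl, carboxyl and benzyl groups finish all-cis.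

**Step 6**
Reactants: 10 (2R,3S,4R)-2-(3,4,5-trimethoxyphenyl)-4-[(2,4,5-trimethoxyphenyl)methyl]oxolane-3-carboxylic acid
Product: 11 [(2R,3R,4R)-2-(3,4,5-trimethoxyphenyl)-4-[(2,4,5-trimethoxyphenyl)methyl]oxolan-3-yl]methanol (target)
Conditions: BH3·THF (2.5 equiv), THF, 0 °C → rt; MeOH then H2O
Reagents that add atoms: none
Why: Chemoselective borane reduction of a carboxylic acid (acyloxyborane pathway) under non-basic conditions, so the epimerisable C3 and the retro-oxa-Michael-prone C2 keep their configuration.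

**Compound list**
1 | 2,4,5-trimethoxybenzaldehyde | COc1cc(OC)c(OC)cc1C=O | starting material
2 | vinylmagnesium bromide | C=C[Mg]Br | starting material
3 | (1S)-1-(2,4,5-trimethoxyphenyl)prop-2-en-1-ol | C=C[C@H](O)c1cc(OC)c(OC)cc1OC | intermediate
4 | ethyl 3-oxo-3-(3,4,5-trimethoxyphenyl)propanoate | CCOC(=O)CC(=O)c1cc(OC)c(OC)c(OC)c1 | starting material
5 | (1S)-1-(2,4,5-trimethoxyphenyl)prop-2-en-1-yl 3-oxo-3-(3,4,5-trimethoxyphenyl)propanoate | C=C[C@H](OC(=O)CC(=O)c1cc(OC)c(OC)c(OC)c1)c1cc(OC)c(OC)cc1OC | intermediate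
6 | (1S)-1-(2,4,5-trimethoxyphenyl)prop-2-en-1-yl 2-diazo-3-oxo-3-(3,4,5-trimethoxyphenyl)propanoate | C=C[C@H](OC(=O)C(=[N+]=[N-])C(=O)c1cc(OC)c(OC)c(OC)c1)c1cc(OC)c(OC)cc1OC | intermediate
7 | (1R,4S,5S)-1-(3,4,5-trimethoxybenzoyl)-4-(2,4,5-trimethoxyphenyl)-3-oxabicyclo[3.1.0]hexan-2-one (aryl anti to the cyclopropane CH2) | O=C1O[C@H](c3cc(OC)c(OC)cc3OC)[C@H]2C[C@@]12C(=O)c4cc(OC)c(OC)c(OC)c4 | intermediate
8 | (3S,3aR)-6-(3,4,5-trimethoxyphenyl)-3-(2,4,5-trimethoxyphenyl)-3a,4-dihydro-1H,3H-furo[3,4-c]furan-1-one | O=C1O[C@H](c3cc(OC)c(OC)cc3OC)[C@H]2COC(c3cc(OC)c(OC)c(OC)c3)=C12 | intermediate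
9 | (4R)-2-(3,4,5-trimethoxyphenyl)-4-[(2,4,5-trimethoxyphenyl)methyl]-4,5-dihydrofuran-3-carboxylic acid | COc1cc(OC)c(OC)cc1C[C@H]1COC(c2cc(OC)c(OC)c(OC)c2)=C1C(=O)O | intermediate
10 | (2R,3S,4R)-2-(3,4,5-trimethoxyphenyl)-4-[(2,4,5-trimethoxyphenyl)methyl]oxolane-3-carboxylic acid (all-cis) | COc1cc(OC)c(OC)cc1C[C@H]1CO[C@@H](c2cc(OC)c(OC)c(OC)c2)[C@H]1C(=O)O | intermediate
11 | [(2R,3R,4R)-2-(3,4,5-trimethoxyphenyl)-4-[(2,4,5-trimethoxyphenyl)methyl]oxolan-3-yl]methanol | COc1cc(OC)c(OC)cc1C[C@H]1CO[C@@H](c2cc(OC)c(OC)c(OC)c2)[C@H]1CO | target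

**Totals**
Total step count: 6. Longest linear sequence: 6 (1 → 3 → 5 → 6 → 8 → 10 → 11).

**Three steps most likely to fail, with fallbacks**

1. Step 4. The carbenoid may attack the electron-rich 2,4,5-trimethoxyphenyl ring instead of the alkene, the exo/endo ratio of the cyclopropanation may be modest, and the iodide-triggered ring expansion may be slow or accompanied by Krapcho-type loss of the benzylic ester. The fallback sets out from 5 and comes back at 8, and bypasses the diazo compound. α-Iodination of 5 (NIS, CH2Cl2, 0 °C) gives (1S)-1-(2,4,5-trimethoxyphenyl)prop-2-en-1-yl 2-iodo-3-oxo-3-(3,4,5-trimethoxyphenyl)propanoate F1. Iodine-atom-transfer 5-exo radical cyclisation (Et3B/air, benzene, rt) gives (4S,5S)-4-(iodomethyl)-5-(2,4,5-trimethoxyphenyl)-3-(3,4,5-trimethoxybenzoyl)oxolan-2-one F2, 4,5-trans through the usual chair-like transition state of a 4-substituted hexenyl radical. K2CO3 in MeCN (rt → 50 °C) then closes the keto-enolate oxygen onto the CH2I group to give 8; any C-alkylated material is 7, which the liberated iodide converts into 8.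

2. Step 5. Saturating the push-pull tetrasubstituted alkene may need conditions that also hydrogenolyse the C2–O1 benzylic ether of the product, and facial control rests on one benzyl group once the lactone is open. The fallback sets out from 8 and comes back at 11. Only the C=C is hydrogenated, with a non-hydrogenolysing catalyst on the intact bicycle (H2 5 bar, 5% Rh/Al2O3, EtOAc), where convex-face addition gives (3S,3aR,6R,6aS)-6-(3,4,5-trimethoxyphenyl)-3-(2,4,5-trimethoxyphenyl)tetrahydro-1H,3H-furo[3,4-c]furan-1-one F3. LiAlH4 (THF, 0 °C) opens the lactone to (S)-[(3R,4R,5R)-4-(hydroxymethyl)-5-(3,4,5-trimethoxyphenyl)oxolan-3-yl](2,4,5-trimethoxyphenyl)methanol F4. Ionic deoxygenation (Et3SiH, TFA, CH2Cl2, −40 °C) removes only the hydroxyl on the 2,4,5-trimethoxyphenyl carbinol, whose cation is far better stabilised than one at C2, and gives 11 directly.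

3. Step 2. The very electron-rich allylic benzylic alcohol and its ester may ionise, transpose to the cinnamyl isomer or racemise at 95 °C. The fallback sets out from 3 and comes back at 5 without heating. Acetylation (Ac2O, Et3N, DMAP, CH2Cl2, 0 °C) gives (1S)-1-(2,4,5-trimethoxyphenyl)prop-2-en-1-yl acetate F5. Crossed Claisen condensation of its lithium enolate (LiHMDS 2.1 equiv, THF, −78 °C) with 3,4,5-trimethoxybenzoyl chloride, quenched with AcOH at −78 °C, gives 5.

**Further compounds**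
F1 | step 4 | (1S)-1-(2,4,5-trimethoxyphenyl)prop-2-en-1-yl 2-iodo-3-oxo-3-(3,4,5-trimethoxyphenyl)propanoate (C2 epimers) | C=C[C@H](OC(=O)C(I)C(=O)c1cc(OC)c(OC)c(OC)c1)c1cc(OC)c(OC)cc1OC
F2 | step 4 | (4S,5S)-4-(iodomethyl)-5-(2,4,5-trimethoxyphenyl)-3-(3,4,5-trimethoxybenzoyl)oxolan-2-one (C3 epimers) | O=C1O[C@H](c2cc(OC)c(OC)cc2OC)[C@@H](CI)C1C(=O)c1cc(OC)c(OC)c(OC)c1
F3 | step 5 | (3S,3aR,6R,6aS)-6-(3,4,5-trimethoxyphenyl)-3-(2,4,5-trimethoxyphenyl)tetrahydro-1H,3H-furo[3,4-c]furan-1-one | O=C1O[C@H](c3cc(OC)c(OC)cc3OC)[C@H]2CO[C@@H](c3cc(OC)c(OC)c(OC)c3)[C@@H]12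
F4 | step 5 | (S)-[(3R,4R,5R)-4-(hydroxymethyl)-5-(3,4,5-trimethoxyphenyl)oxolan-3-yl](2,4,5-trimethoxyphenyl)methanol | COc1cc(OC)c(OC)cc1[C@@H](O)[C@H]1CO[C@@H](c2cc(OC)c(OC)c(OC)c2)[C@H]1CO
F5 | step 2 | (1S)-1-(2,4,5-trimethoxyphenyl)prop-2-en-1-yl acetate | C=C[C@H](OC(C)=O)c1cc(OC)c(OC)cc1OC
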